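In a one-step world with ligand in excess (pseudo-first-order), a complex responds to the product of ligand concentration and time, so I called the charged concentration times the time the exposure, E. The decision before me was whether elm could keep its charge of 0.360 M: its two-exchanged complex had to stand clear of the scatter, or I would have to charge more.

common to all: starting complex 0.45 M

|  | incoming ligand | remark | time |
|---|---|---|---|
| Tuesday's | 0.74 M | run made earlier |  |
| Friday's | 1.4 M | run made earlier |  |
| elm | 0.360 M |  | 8.0 min |
| cedar | 0.450 M |  | 8.0 min |
| ash | 1.80 M |  | 8.0 min |

| run | time / min | complex with two exchanged / % | complex with three exchanged / % |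
|---|---|---|---|
| Tuesday's | 0.417 | 0.8 | 0 |
| Tuesday's | 0.833 | 0.1 | 0.2 |
| Tuesday's | 1.50 | 1.3 | 0.9 |
| Tuesday's | 3.00 | 1.8 | 0.4 |
| Tuesday's | 6.00 | 5.8 | 3.3 |
| Friday's | 1.00 | 1.9 | 1.1 |
| Friday's | 2.50 | 5.1 | 3.3 |
| Friday's | 3.00 | 6.2 | 5.5 |
| Friday's | 5.00 | 7.2 | 6.1 |
| Friday's | 6.00 | 6.8 | 6.4 |

(readings scatter by 0.5 percentage points)

- which of these holds the largest part of the starting complex at the end of elm (complex with two exchanged / starting complex / complex with three exchanged / complex with four exchanged / complex with one exchanged)
- which of these holds the largest part of the starting complex at the end of cedar (complex with two exchanged / starting complex / complex with three exchanged / complex with four exchanged / complex with one exchanged)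
- which of these holds the largest part of the starting complex at the end of ash (complex with two exchanged / starting complex / complex with three exchanged / complex with four exchanged / complex with one exchanged)
- final complex with two exchanged in elm, as a percentage of the starting complex charged



For elm, E came to 173 M·s. The exposure brought the runs together: Tuesday's run at 6.00 min had 266 M·s and read 5.8%, while Friday's at 3.00 min had 252 M·s and read 6.2%. Elm fell between Tuesday's reading of 1.8% at 133 M·s and Friday's 5.1% at 210 M·s, so straight interpolation gave a first answer of 3.50%.

Then I put that world's flaw back in: elm was charged with less ligand than starting complex, so its ligand was not in excess, and ligand is used up. I took two equal steps, so that the two-exchanged and three-exchanged complexes together equal (kE)²/2, with k the constant of each step. Friday's reading gave k = 0.00195 M⁻¹ s⁻¹. By my reckoning, the share f of elm's starting complex exchanged at least once came to 28.6%, leaving 64.2% of elm's ligand. Using the average of starting and reckoned final ligand, I put elm's exposure at 142 M·s, and the exposures of the two bracketing readings at 124 M·s and 199 M·s. The second round gave 2.59%. Against a scatter of 0.5 percentage points, I kept elm's charge.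

The forecast, by its own reckoning, named starting complex for elm and cedar and complex with one exchanged for ash, and put elm's two-exchanged complex at 2.5%, between 1.2% and 4.5%, saying it “lags its steady value”.

Elm ended with 3.13% of the two-exchanged complex.

    complex with one exchanged + incoming ligand ⇌ leaving ligand + complex with two exchanged (K = 5.85, k = 0.00190 M⁻¹ s⁻¹)
    starting complex ⇌ dormant form (K = 0.450, k = 0.0674 s⁻¹)
    complex with two exchanged + incoming ligand ⇌ leaving ligand + complex with three exchanged (K = 0.790, k = 0.0224 M⁻¹ s⁻¹)
    complex with three exchanged + incoming ligand ⇌ leaving ligand + complex with four exchanged (K = 72.4, k = 0.0123 M⁻¹ s⁻¹)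
    leaving ligand + starting complex → side product (k = 0.00685 M⁻¹ s⁻¹)
    starting complex + incoming ligand ⇌ leaving ligand + complex with one exchanged (K = 1.60, k = 0.0132 M⁻¹ s⁻¹)

At its charged exposure of 173 M·s, that is more than Tuesday's reading of 1.8% and less than Friday's reading of 5.1%. Elm kept 38% of its ligand, less than my 64.2%. A neighbouring flask, the same as elm but charged with 0.90 M of ligand, had an exposure of 432 M·s; Friday's run at 5.00 min, with 420 M·s, read 7.2%, and the neighbour ended with 7.41% of the two-exchanged complex.

(The earlier runs and the new flask stem from a simulated flask from invented constants, noise included.)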